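**Retrosynthetic overview**

1. 3-Hydroxyglabrol ⇐ cleavage of two aryl silyl ethers ⇐ double Stille prenylation of a C8,C3'-diiodide ⇐ oxidation of a C4 carbinol to the ketone. Iodine stands in for prenyl because a C8 prenyl group would capture a cation at C2.
2. Ring C ⇐ one enantioselective formal [4+2] annulation: an O-aryl oxocarbenium ion (C2=O1+, conjugated with C8a=C4a of ring A) takes up the C3=C4 bond of (Z)-1,2-bis(trimethylsilyloxy)ethene. This forms C2–C3 and C4–C4a and sets C2 and C3; C4 arrives as a carbinol.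
3. Enabling feature: ring A is a resorcinol ring with O1 on C8a, so C4a is ortho to O1 and para to the C7 oxygen, a strongly nucleophilic arene carbon next to the cation-bearing oxygen. C8 is blocked by iodine, and the para oxygen of ring B stabilises the cation at C2.
4. Oxocarbenium precursor ⇐ O-aryl O-acetyl acetal ⇐ ring-B aldehyde + acetyl bromide + ring-A phenol; two-carbon unit ⇐ vinylene carbonate.
5. Ring order: rings A and B are bought (2-iodoresorcinol, 4-hydroxy-3-iodobenzaldehyde); ring C is the only ring formed (step 5).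

Key step: step 5

Remark on the chemistry: the sense of induction of the chiral acid in step 5 cannot be deduced from precedent; it is assumed that the antipode giving the (2R) series is identified in a first run and then used.

Abbreviations: TBS = tert-butyldimethylsilyl; TMS = trimethylsilyl; MOM = methoxymethyl.

**Route**

Step 1
Reactants: 1 2-iodobenzene-1,3-diol (2-iodoresorcinol)
Product: 2 3-(TBS-oxy)-2-iodophenol
Conditions: TBSCl (1.0 equiv), imidazole, CH2Cl2–DMF, 0 °C
Reagents that add atoms: tert-butyldimethylsilyl chloride, CC(C)(C)[Si](C)(C)Cl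
Why: Silyl ether formation on a symmetric diol: the two hydroxyl groups are equivalent, so only the degree of silylation needs control, and over- and unsilylated material should be separable and recyclable.

Step 2
Reactants: 3 4-hydroxy-3-iodobenzaldehyde
Product: 4 4-(TBS-oxy)-3-iodobenzaldehyde
Conditions: TBSCl, imidazole, DMF, rt
Reagents that add atoms: tert-butyldimethylsilyl chloride, CC(C)(C)[Si](C)(C)Cl
Why: Standard phenol silylation that leaves the aldehyde alone; the para-formyl group makes the aryl silyl ether oxygen poorly nucleophilic, so it should survive the acyl bromide of step 3.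

Step 3
Reactants: 4 4-(TBS-oxy)-3-iodobenzaldehyde; 2 3-(TBS-oxy)-2-iodophenol
Product: 6 [4-(TBS-oxy)-3-iodophenyl][3-(TBS-oxy)-2-iodophenoxy]methyl acetate (racemic), via bromo acetate 5 (not isolated)
Conditions: AcBr (1.05 equiv), ZnBr2 (2 mol %), CH2Cl2, −20 to 0 °C; then 2, iPr2NEt, CH2Cl2, −20 °C to rt
Reagents that add atoms: acetyl bromide, CC(=O)Br
Why: Acyl bromides add to aldehydes under ZnBr2 catalysis to give α-bromoalkyl esters, and the benzylic bromide, which ionises easily next to the para-silyloxyphenyl ring, O-alkylates the phenol under amine base as in acyloxyalkyl ether formation; the new acetal carbon is racemic and becomes planar again in step 5.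

Step 4
Reactants: 7 vinylene carbonate (1,3-dioxol-2-one)
Product: 8 (Z)-1,2-bis(TMS-oxy)ethene
Conditions: MeLi (3 equiv), THF, −78 °C; then TMSCl, −78 °C to rt; distillation
Reagents that add atoms: chlorotrimethylsilane, C[Si](C)(C)Cl
Why: Methyllithium cleaves the cyclic carbonate by repeated addition–elimination at the carbonyl carbon (which ends as tert-butoxide) and releases the cis-enediolate, which is O-silylated; the (Z) geometry is inherited from the ring.

Step 5
Reactants: 6 [4-(TBS-oxy)-3-iodophenyl][3-(TBS-oxy)-2-iodophenoxy]methyl acetate; 8 (Z)-1,2-bis(TMS-oxy)ethene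
Product: 12 (2R,3S,4RS)-7-(TBS-oxy)-2-[4-(TBS-oxy)-3-iodophenyl]-8-iodo-3,4-dihydro-2H-chromene-3,4-diol, via oxocarbenium ion 9 (not isolated), via open-chain aldehyde 10 (not isolated), via bis(trimethylsilyl) ether 11 (not isolated)
Conditions: chiral N-triflyl imidodiphosphorimidate acid (IDPi built from two 3,3'-bis[3,5-bis(trifluoromethyl)phenyl]-BINOL units; 3 mol %), 8 (1.5 equiv), toluene, −78 to −40 °C; then 1 M aq. citric acid–THF, 0 °C
Reagents that add atoms: none
Why: Proposed new method: the silylated chiral acid (formed from the acid and a little 8) takes acetate from 6 and gives the (E)-O-aryl oxocarbenium ion 9 as a contact ion pair with the confined chiral anion; C3 of enol silane 8 adds to C2 (Mukaiyama-type addition, enantio-determining) to give aldehyde 10, whose silyl-activated carbonyl is attacked at once by C4a of ring A (Friedel–Crafts hydroxyalkylation), so that a cationic 2-oxadiene (C4a=C8a–O1=C2) and the C3=C4 enol double bond combine in a polar, stepwise formal [4+2] cycloaddition, and the silyl ether 11 is hydrolysed on work-up. The closest known reaction types are the Lewis acid-promoted oxa-Povarov synthesis of chromans from aryl oxocarbenium ions and alkenes, the Povarov reaction of N-aryl iminium ions with enol ethers, and the imidodiphosphorimidate-catalysed enantioselective addition of enol silanes to oxocarbenium ions released from O-acetyl acetals; what is new is an enol silane as the two-carbon partner of an O-aryl oxocarbenium ion and the control of this annulation by a chiral counter-anion. Ring C is closed through the C4–C4a bond by a 6-exo-trig attack of the arene on the activated aldehyde. C2 is set by the chiral anion, which shields one face of 9; C3 is set relative to C2 in a chair-like transition state in which ring B and the C3 silyloxy group are both pseudo-equatorial, which gives the 2,3-trans relationship; C4 is not controlled and is erased in step 6. The step needs chemoselective ionisation and regioselective ring closure: acetate is the only leaving group because only the acetyl oxygen is silylated and loss of the aryloxy group would give a far less stable acyloxycarbenium ion, and the arene closes at C4a alone because this carbon is ortho to O1 and para to the C7 silyloxy group, C8 is blocked by iodine, and the ortho carbons of ring B are meta to its oxygen.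

Step 6
Reactants: 12 (2R,3S,4RS)-7-(TBS-oxy)-2-[4-(TBS-oxy)-3-iodophenyl]-8-iodo-3,4-dihydro-2H-chromene-3,4-diol
Product: 13 (2R,3R)-7-(TBS-oxy)-2-[4-(TBS-oxy)-3-iodophenyl]-3-hydroxy-8-iodo-2,3-dihydro-4H-chromen-4-one
Conditions: DDQ (1.2 equiv), 1,4-dioxane, rt
Reagents that add atoms: none
Why: DDQ abstracts hydride from the carbinol C4–H of the electron-rich 2,4-dioxygenated benzylic alcohol (quinone oxidation of a benzylic alcohol) and leaves the non-benzylic C3 hydroxyl alone; both C4 epimers converge on one ketone, and C2 and C3 are untouched (the C3 descriptor changes from S to R only through the priority change at C4).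

Step 7
Reactants: 13 (2R,3R)-7-(TBS-oxy)-2-[4-(TBS-oxy)-3-iodophenyl]-3-hydroxy-8-iodo-2,3-dihydro-4H-chromen-4-one
Product: 14 (2R,3R)-7-(TBS-oxy)-2-[4-(TBS-oxy)-3-(3-methylbut-2-enyl)phenyl]-3-hydroxy-8-(3-methylbut-2-enyl)-2,3-dihydro-4H-chromen-4-one
Conditions: tributyl(3-methylbut-2-enyl)stannane (3 equiv), Pd(PPh3)4 (10 mol %), toluene, 100 °C
Reagents that add atoms: tributyl(3-methylbut-2-enyl)stannane, CCCC[Sn](CCCC)(CCCC)CC=C(C)C
Why: Migita–Kosugi–Stille coupling under neutral conditions: zerovalent palladium inserts into both aryl–iodine bonds and the prenyl group is transferred from tin and coupled at its unsubstituted terminus, so both 3-methylbut-2-enyl groups enter at the carbons fixed by the iodines without exposing the base-sensitive 3-hydroxychromanone to base.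

Step 8
Reactants: 14 (2R,3R)-7-(TBS-oxy)-2-[4-(TBS-oxy)-3-(3-methylbut-2-enyl)phenyl]-3-hydroxy-8-(3-methylbut-2-enyl)-2,3-dihydro-4H-chromen-4-one
Product: 15 3-hydroxyglabrol, (2R,3R)-3,7-dihydroxy-2-[4-hydroxy-3-(3-methylbut-2-enyl)phenyl]-8-(3-methylbut-2-enyl)-2,3-dihydro-4H-chromen-4-one
Conditions: KHF2, MeOH, rt
Reagents that add atoms: none
Why: KHF2 in methanol cleaves phenolic silyl ethers by fluoride attack at silicon under weakly acidic, non-basic conditions, which should avoid base-induced ring opening or epimerisation of the dihydroflavonol and acid-induced cyclisation of the ortho-prenyl phenols.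

**Compound list**

1 | 2-iodobenzene-1,3-diol (2-iodoresorcinol) | Oc1cccc(O)c1I | starting material
2 | 3-(TBS-oxy)-2-iodophenol | Oc1cccc(O[Si](C)(C)C(C)(C)C)c1I | intermediate
3 | 4-hydroxy-3-iodobenzaldehyde | O=Cc1ccc(O)c(I)c1 | starting material
4 | 4-(TBS-oxy)-3-iodobenzaldehyde | O=Cc1ccc(O[Si](C)(C)C(C)(C)C)c(I)c1 | intermediate
5 | bromo[4-(TBS-oxy)-3-iodophenyl]methyl acetate (racemic) | CC(=O)OC(Br)c1ccc(O[Si](C)(C)C(C)(C)C)c(I)c1 | intermediate
6 | [4-(TBS-oxy)-3-iodophenyl][3-(TBS-oxy)-2-iodophenoxy]methyl acetate (racemic) | CC(=O)OC(Oc1cccc(O[Si](C)(C)C(C)(C)C)c1I)c1ccc(O[Si](C)(C)C(C)(C)C)c(I)c1 | intermediate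
7 | vinylene carbonate (1,3-dioxol-2-one) | O=C1OC=CO1 | starting material
8 | (Z)-1,2-bis(TMS-oxy)ethene | C[Si](C)(C)O/C=C\O[Si](C)(C)C | intermediate
9 | (E)-[4-(TBS-oxy)-3-iodophenyl]methylidene[3-(TBS-oxy)-2-iodophenyl]oxonium (O-aryl oxocarbenium ion, paired with the catalyst anion) | CC(C)(C)[Si](C)(C)Oc1ccc(/C=[O+]/c2cccc(O[Si](C)(C)C(C)(C)C)c2I)cc1I | intermediate
10 | (2R,3R)-3-[4-(TBS-oxy)-3-iodophenyl]-3-[3-(TBS-oxy)-2-iodophenoxy]-2-(TMS-oxy)propanal | CC(C)(C)[Si](C)(C)Oc1ccc(cc1I)[C@@H](Oc1cccc(O[Si](C)(C)C(C)(C)C)c1I)[C@@H](O[Si](C)(C)C)C=O | intermediate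
11 | (2R,3R,4RS)-7-(TBS-oxy)-2-[4-(TBS-oxy)-3-iodophenyl]-8-iodo-3,4-bis(TMS-oxy)-3,4-dihydro-2H-chromene (C4 epimers) | CC(C)(C)[Si](C)(C)Oc1ccc(cc1I)[C@H]1Oc2c(I)c(O[Si](C)(C)C(C)(C)C)ccc2C(O[Si](C)(C)C)[C@@H]1O[Si](C)(C)C | intermediate
12 | (2R,3S,4RS)-7-(TBS-oxy)-2-[4-(TBS-oxy)-3-iodophenyl]-8-iodo-3,4-dihydro-2H-chromene-3,4-diol (C4 epimers; 2,3-trans) | CC(C)(C)[Si](C)(C)Oc1ccc(cc1I)[C@H]1Oc2c(I)c(O[Si](C)(C)C(C)(C)C)ccc2C(O)[C@@H]1O | intermediate
13 | (2R,3R)-7-(TBS-oxy)-2-[4-(TBS-oxy)-3-iodophenyl]-3-hydroxy-8-iodo-2,3-dihydro-4H-chromen-4-one | CC(C)(C)[Si](C)(C)Oc1ccc(cc1I)[C@H]1Oc2c(I)c(O[Si](C)(C)C(C)(C)C)ccc2C(=O)[C@@H]1O | intermediate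
14 | (2R,3R)-7-(TBS-oxy)-2-[4-(TBS-oxy)-3-(3-methylbut-2-enyl)phenyl]-3-hydroxy-8-(3-methylbut-2-enyl)-2,3-dihydro-4H-chromen-4-one | CC(C)=CCc1cc(ccc1O[Si](C)(C)C(C)(C)C)[C@H]1Oc2c(CC=C(C)C)c(O[Si](C)(C)C(C)(C)C)ccc2C(=O)[C@@H]1O | intermediate
15 | 3-hydroxyglabrol, (2R,3R)-3,7-dihydroxy-2-[4-hydroxy-3-(3-methylbut-2-enyl)phenyl]-8-(3-methylbut-2-enyl)-2,3-dihydro-4H-chromen-4-one | CC(C)=CCc1cc([C@H]2Oc3c(ccc(O)c3CC=C(C)C)C(=O)[C@@H]2O)ccc1O | target

**Step count and risks**

Total step count: 8. Longest linear sequence: 6 steps (3 → 4 → 6 → 12 → 13 → 14 → 15; steps 2, 3, 5, 6, 7, 8).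

Steps most likely to fail:

1. Step 5 (proposed new method). What may go wrong:
   - insufficient facial discrimination of the oxocarbenium ion by the chiral anion;
   - loss of the trans preference in the C2–C3 bond formation;
   - arrest at the open-chain aldehyde or its capture by a second molecule of the enol silane;
   - acid-induced ionisation at the benzylic C4 carbinol, or protodeiodination at C8.

   Fallback (known chemistry, chalcone epoxide route): it sets out from 3 and returns to the route at 13. 3 is converted with MOMCl and iPr2NEt into 3-iodo-4-(methoxymethoxy)benzaldehyde F1. Purchased 1-(2,4-dihydroxyphenyl)ethanone is iodinated between its hydroxyl groups (I2, HIO3, aq. EtOH) to 1-(2,4-dihydroxy-3-iodophenyl)ethanone F2 and protected (NaH, MOMCl, DMF) as 1-[3-iodo-2,4-bis(methoxymethoxy)phenyl]ethanone F3. Claisen–Schmidt condensation of F1 and F3 (KOH, EtOH) should give the (E)-chalcone F4. Juliá–Colonna epoxidation (poly-L-leucine, urea–H2O2, DBU, THF) should give the (αR,βS)-epoxy ketone F5. HCl in MeOH–THF removes the three MOM groups, and the freed 2'-phenol opens the epoxide at the benzylic carbon with inversion to give the 2,3-trans dihydroflavonol F6. The two phenols of F6 are then silylated selectively (TBSCl, imidazole, DMF, 0 °C) to give 13.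

2. Step 3. What may go wrong: acyl transfer instead of O-alkylation (the phenol attacks the acetyl group of the bromo acetate, or the bromo acetate reverts to aldehyde and acetyl bromide, which then acetylates the phenol), and hydrolysis of the labile acetal during purification.

   Fallback (reductive acetylation of an aryl ester): it sets out from 4 and 2 and returns at 6. Pinnick oxidation of 4 (NaClO2, NaH2PO4, 2-methylbut-2-ene, t-BuOH–H2O) should give 4-(TBS-oxy)-3-iodobenzoic acid F7. Esterification with 2 (EDC, DMAP, CH2Cl2) should give the aryl ester 3-(TBS-oxy)-2-iodophenyl 4-(TBS-oxy)-3-iodobenzoate F8. Reduction with i-Bu2AlH at −78 °C and trapping of the aluminium hemiacetal in the cold with Ac2O, pyridine and DMAP should give 6.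

3. Step 7. What may go wrong: slow oxidative addition at the C8–iodine bond, which is flanked by two oxygen substituents, leading to mono-coupling or protodeiodination; and transfer of the prenyl group through its substituted terminus, giving 1,1-dimethylallyl isomers.

   Fallback (allylation, then cross-metathesis): it sets out from 13 and returns at 14. Stille coupling with allyltributylstannane (Pd(PPh3)4, toluene, 100 °C), which is sterically less demanding and has no regiochemical ambiguity, should give the bis-allyl compound F9. Olefin cross-metathesis with excess 2-methylbut-2-ene (second-generation Grubbs catalyst, CH2Cl2, 40 °C) should convert both allyl groups into prenyl groups and give 14.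

**Further compounds**

F1 | step 5 | 3-iodo-4-(methoxymethoxy)benzaldehyde | O=Cc1ccc(OCOC)c(I)c1
F2 | step 5 | 1-(2,4-dihydroxy-3-iodophenyl)ethanone | CC(=O)c1ccc(O)c(I)c1O
F3 | step 5 | 1-[3-iodo-2,4-bis(methoxymethoxy)phenyl]ethanone | CC(=O)c1ccc(OCOC)c(I)c1OCOC
F4 | step 5 | (E)-1-[3-iodo-2,4-bis(methoxymethoxy)phenyl]-3-[3-iodo-4-(methoxymethoxy)phenyl]prop-2-en-1-one | COCOc1ccc(/C=C/C(=O)c2ccc(OCOC)c(I)c2OCOC)cc1I
F5 | step 5 | [(2R,3S)-3-[3-iodo-4-(methoxymethoxy)phenyl]oxiran-2-yl][3-iodo-2,4-bis(methoxymethoxy)phenyl]methanone | COCOc1ccc(cc1I)[C@@H]1O[C@H]1C(=O)c1ccc(OCOC)c(I)c1OCOC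
F6 | step 5 | (2R,3R)-3,7-dihydroxy-2-(4-hydroxy-3-iodophenyl)-8-iodo-2,3-dihydro-4H-chromen-4-one | Oc1ccc(cc1I)[C@H]1Oc2c(I)c(O)ccc2C(=O)[C@@H]1O
F7 | step 3 | 4-(TBS-oxy)-3-iodobenzoic acid | OC(=O)c1ccc(O[Si](C)(C)C(C)(C)C)c(I)c1
F8 | step 3 | 3-(TBS-oxy)-2-iodophenyl 4-(TBS-oxy)-3-iodobenzoate | O=C(Oc1cccc(O[Si](C)(C)C(C)(C)C)c1I)c1ccc(O[Si](C)(C)C(C)(C)C)c(I)c1
F9 | step 7 | (2R,3R)-7-(TBS-oxy)-2-[4-(TBS-oxy)-3-(prop-2-enyl)phenyl]-3-hydroxy-8-(prop-2-enyl)-2,3-dihydro-4H-chromen-4-one | C=CCc1cc(ccc1O[Si](C)(C)C(C)(C)C)[C@H]1Oc2c(CC=C)c(O[Si](C)(C)C(C)(C)C)ccc2C(=O)[C@@H]1O
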